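**Retrosynthetic overview**
- Last disconnection: the C14 angelate ester, giving the free 2,3,14-triol and angelic acid.
- The ring-A oxygens (C2 ketone, then C3-OH, C2-OH, C14-OH) are stripped back to an unoxidised spiro diene lactone.
- Key disconnection: the C5–C9 bond at the spiro centre goes back to the C9–C10 bond of the eudesmanolide alantolactone. In the forward direction this is a 1,2-alkyl shift in the C5 cation, the eudesmane → spirovetivane step of sesquiterpene biosynthesis.
- Ring order: rings A and B of the decalin and the cis-fused lactone are bought with alantolactone. The five-membered ring and the spiro centre are made in step 1 by contraction of ring B. No ring is formed after that.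

Assumption: (+)-alantolactone, the bulk lactone of Inula helenium root sold by several suppliers, is taken as a cheap commercial starting material.

Numbering in the names: eudesmane numbering is kept after the rearrangement (9(10→5)abeo-eudesmane). C5 is the spiro carbon, ring A is C1–C5 plus C10, the five-membered ring B is C5–C9, C14 sits on C10 and C15 on C4. α/β are as in the usual eudesmane drawing (at C5: C6 is β, C9 is α).

**Route**

Step 1
Reactants: 1 (+)-alantolactone
Product: 4 spiro lactone (4S,5R,7R,8R)-9(10→5)abeo-eudesma-1(10),11(13)-dien-12,8β-olide, via C5 eudesmyl cation 2 (not isolated), via C10 spiro cation 3 (not isolated)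
Conditions: HN(SO2CF3)2 (10 mol %), (CF3)2CHOH/CH2Cl2 1:1, −20 °C, stopped at partial conversion with Et3N; recovered 1 and its Δ4 isomer are recycled
Reagents that add atoms: none
Why: Proposed new method: protonation of the C5=C6 alkene at C6 gives tertiary cation 2, C9 then shifts suprafacially from C10 to the α face of C5 (the ring-contracting 1,2-alkyl shift of spirovetivane biosynthesis, which sets C5 as R with C9 α and C6 β and leaves the 4β-methyl untouched), and the new tertiary cation 3 loses H1 to give the trisubstituted 1(10)-alkene, while the fluorinated alcohol and the non-basic triflimide ion give the cation time to rearrange before it simply loses a proton again; closest known reaction type: Wagner–Meerwein ring contraction of decalin cations to spiro[4.5]decanes (acid- or epoxide-triggered eudesmane → spirovetivane and Westphalen-type rearrangements).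

Step 2
Reactants: 4 spiro lactone
Product: 5 enone (4S,5R,7R,8R)-2-oxo-9(10→5)abeo-eudesma-1(10),11(13)-dien-12,8β-olide
Conditions: CrO3, 3,5-dimethylpyrazole, CH2Cl2, −20 °C
Reagents that add atoms: chromium trioxide, O=[Cr](=O)=O
Why: Allylic oxidation with the CrO3·3,5-dimethylpyrazole complex (Salmond oxidation, as in valencene → nootkatone) takes the ring CH2 at C2 in preference to the C14 methyl and to the electron-poor lactone alkene; no stereocentre is formed.

Step 3
Reactants: 5 enone
Product: 7 hydroxy enone (3S,4R,5R,7R,8R)-3α-hydroxy-2-oxo-9(10→5)abeo-eudesma-1(10),11(13)-dien-12,8β-olide, via sodium dienolate 6 (not isolated)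
Conditions: NaN(SiMe3)2, THF, −78 °C; 2-(benzenesulfonyl)-3-phenyloxaziridine; AcOH quench
Reagents that add atoms: 2-(benzenesulfonyl)-3-phenyloxaziridine (Davis oxaziridine), O=S(=O)(c1ccccc1)N1OC1c1ccccc1
Why: Kinetic α′-deprotonation at C3 gives the cross-conjugated dienolate 6, and Davis enolate hydroxylation occurs on the face anti to the neighbouring 4β-methyl, giving the 3α (3S) alcohol, which is also the equatorial epimer.

Step 4
Reactants: 7 hydroxy enone
Product: 9 diol (2S,3S,4R,5R,7R,8R)-2β,3α-dihydroxy-9(10→5)abeo-eudesma-1(10),11(13)-dien-12,8β-olide, via alkoxyborohydride 8 (not isolated)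
Conditions: Me4NBH(OAc)3, MeCN/AcOH 1:1, −30 °C
Reagents that add atoms: none
Why: Saksena–Evans hydroxyl-directed reduction: the C3 hydroxyl binds boron (8) and delivers hydride to the α face of the C2 carbonyl, giving the 2β (2S) alcohol trans to 3α-OH, while the lactone and its methylene group are inert to this mild hydride.

Step 5
Reactants: 9 diol
Product: 10 triol (2S,3S,4R,5R,7R,8R)-2β,3α,14-trihydroxy-9(10→5)abeo-eudesma-1(10),11(13)-dien-12,8β-olide
Conditions: SeO2 (0.3 equiv), t-BuOOH (2 equiv), CH2Cl2, 0 °C, stopped before over-oxidation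
Reagents that add atoms: selenium dioxide, O=[Se]=O (transfers the oxygen); tert-butyl hydroperoxide, CC(C)(C)OO (reoxidant and ultimate oxygen source)
Why: Sharpless SeO2/t-BuOOH allylic hydroxylation (ene reaction, then [2,3] shift) acts at the more substituted alkene carbon C10, whose only allylic hydrogens are on C14 because C5 is quaternary, so the primary allylic alcohol forms with the alkene returned to the 1(10) position; no stereocentre is formed.

Step 6
Reactants: 10 triol; 11 angelic acid
Product: 13 target (2S,3S,4R,5R,7R,8R)-14-angeloyloxy-2β,3α-dihydroxy-9(10→5)abeo-eudesma-1(10),11(13)-dien-12,8β-olide, via mixed anhydride 12 (not isolated)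
Conditions: 11 (1.1 equiv), 2,4,6-Cl3C6H2COCl, Et3N, toluene, 23 °C; then 10, 60 °C, no DMAP
Reagents that add atoms: none
Why: Yamaguchi mixed-anhydride esterification run without DMAP transfers the angeloyl group with its Z geometry intact, and the primary allylic C14 hydroxyl reacts far faster than the two secondary hydroxyls.

**Compound list**
1 | (+)-alantolactone, (4S,7R,8R,10R)-eudesma-5,11(13)-dien-12,8β-olide (4β-CH3, 10β-CH3, cis-fused α-methylene lactone on the β face) | C=C1C(=O)O[C@@H]2C[C@@]3(C)CCC[C@H](C)C3=C[C@H]12 | starting material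
2 | C5 eudesmyl cation (1 protonated at C6, tertiary cation at C5) | C=C1C(=O)O[C@@H]2C[C@@]3(C)CCC[C@H](C)[C+]3C[C@H]12 | intermediate
3 | C10 spiro cation (C9 now bonded to C5, tertiary cation at C10) | C=C1C(=O)O[C@@H]2C[C@@]3(C[C@H]12)[C+](C)CCC[C@@H]3C | intermediate
4 | (4S,5R,7R,8R)-9(10→5)abeo-eudesma-1(10),11(13)-dien-12,8β-olide (spiro C5 with C6 β and C9 α, 4β-CH3) | C=C1C(=O)O[C@@H]2C[C@@]3(C[C@H]12)C(C)=CCC[C@@H]3C | intermediate
5 | (4S,5R,7R,8R)-2-oxo-9(10→5)abeo-eudesma-1(10),11(13)-dien-12,8β-olide | C=C1C(=O)O[C@@H]2C[C@@]3(C[C@H]12)C(C)=CC(=O)C[C@@H]3C | intermediate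
6 | sodium 1(10),2-dien-2-olate of 5 (cross-conjugated dienolate, C2–ONa, C2=C3) | C=C1C(=O)O[C@@H]2C[C@@]3(C[C@H]12)C(C)=CC([O-])=C[C@@H]3C.[Na+] | intermediate
7 | (3S,4R,5R,7R,8R)-3α-hydroxy-2-oxo-9(10→5)abeo-eudesma-1(10),11(13)-dien-12,8β-olide | C=C1C(=O)O[C@@H]2C[C@@]3(C[C@H]12)C(C)=CC(=O)[C@@H](O)[C@@H]3C | intermediate
8 | tetramethylammonium diacetoxy(hydrido)borate bound through the C3 oxygen of 7 | C=C1C(=O)O[C@@H]2C[C@@]3(C[C@H]12)C(C)=CC(=O)[C@@H](O[BH-](OC(C)=O)OC(C)=O)[C@@H]3C.C[N+](C)(C)C | intermediate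
9 | (2S,3S,4R,5R,7R,8R)-2β,3α-dihydroxy-9(10→5)abeo-eudesma-1(10),11(13)-dien-12,8β-olide | C=C1C(=O)O[C@@H]2C[C@@]3(C[C@H]12)C(C)=C[C@H](O)[C@@H](O)[C@@H]3C | intermediate
10 | (2S,3S,4R,5R,7R,8R)-2β,3α,14-trihydroxy-9(10→5)abeo-eudesma-1(10),11(13)-dien-12,8β-olide | C=C1C(=O)O[C@@H]2C[C@@]3(C[C@H]12)C(CO)=C[C@H](O)[C@@H](O)[C@@H]3C | intermediate
11 | angelic acid, (Z)-2-methylbut-2-enoic acid | C/C=C(/C)C(=O)O | starting material
12 | angelic 2,4,6-trichlorobenzoic anhydride | C/C=C(/C)C(=O)OC(=O)c1c(Cl)cc(Cl)cc1Cl | intermediate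
13 | CNP0224912.1, (2S,3S,4R,5R,7R,8R)-14-angeloyloxy-2β,3α-dihydroxy-9(10→5)abeo-eudesma-1(10),11(13)-dien-12,8β-olide | C=C1C(=O)O[C@@H]2C[C@@]3(C[C@H]12)C(COC(=O)/C(C)=C\C)=C[C@H](O)[C@@H](O)[C@@H]3C | target

**Totals**
Total step count: 6. Longest linear sequence: 6 steps (from 1).

**Three steps most likely to fail**

Step 1 is the weakest step by a wide margin. In cation 2 the C14 methyl on the β face is aligned with the empty orbital at least as well as the C9 bond on the α face, so the 1,2-methyl shift to an eremophilanolide competes directly. The cation can also just lose H4 to give the Δ4 isomer, and the six-to-five contraction is not downhill for a simple cation. The fallback sets out from 1 and comes back at 9. It runs the same C9 shift on a substrate where the C9–C10 bond is antiperiplanar to a leaving β-oxygen on C5 and epoxide strain pays for the contraction. Isomerisation of 1 (TsOH, benzene, 80 °C) gives the Δ4 isomer eudesma-4,11(13)-dien-12,8β-olide F1. Allylic oxidation (CrO3, 3,5-dimethylpyrazole; the C6 ketone is separated) gives 3-oxo-eudesma-4,11(13)-dien-12,8β-olide F2. Luche reduction (NaBH4, CeCl3·7H2O, MeOH, −78 °C) gives the equatorial alcohol 3β-hydroxy-eudesma-4,11(13)-dien-12,8β-olide F3. Hydroxyl-directed epoxidation (VO(acac)2, t-BuOOH, CH2Cl2) gives 3β-hydroxy-4β,5β-epoxy-eudesm-11(13)-en-12,8β-olide F4. Ti(OiPr)4 then BF3·OEt2 (CH2Cl2, −78 °C) opens the C5–O bond with migration of C9 and loss of H1 to give 3β,4β-dihydroxy-9(10→5)abeo-eudesma-1(10),11(13)-dien-12,8β-olide F5. Pinacol rearrangement of this cis-diol (TsOH, CH2Cl2) moves the axial H3α, which is antiperiplanar to the leaving 4β-oxygen, onto C4, so C4 ends with 4α-H and 4β-CH3 in 3-oxo-9(10→5)abeo-eudesma-1(10),11(13)-dien-12,8β-olide F6. Enolate hydroxylation at the allylic C2 (NaN(SiMe3)2, Davis oxaziridine; equilibrates to the equatorial alcohol) gives 2β-hydroxy-3-oxo-9(10→5)abeo-eudesma-1(10),11(13)-dien-12,8β-olide F7. Me4NBH(OAc)3 then reduces C3 anti to the 2β-hydroxyl and gives 9.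

Step 5 runs SeO2 on an unprotected allylic diol. The new primary allylic alcohol can be oxidised on to the enal, and the diol can tie up selenium as selenite esters. The fallback sets out from 9 and comes back at 10. Silylation (Et3SiOSO2CF3, 2,6-lutidine, CH2Cl2, −78 °C) gives 2β,3α-bis(triethylsilyloxy)-9(10→5)abeo-eudesma-1(10),11(13)-dien-12,8β-olide F8. SeO2/t-BuOOH then meets no free alcohol and gives 14-hydroxy-2β,3α-bis(triethylsilyloxy)-9(10→5)abeo-eudesma-1(10),11(13)-dien-12,8β-olide F9. HF·pyridine (THF, 0 °C) gives 10.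

Step 6 can fail through over-acylation of the secondary hydroxyls at 60 °C or through Z-to-E isomerisation of the angeloyl group to the tiglate. The fallback sets out from 10 and comes back at 13, and makes the ester by O-alkylation of the carboxylate instead of acylation of the alcohol. CBr4/PPh3 (CH2Cl2, −40 °C) converts only the primary allylic hydroxyl into 14-bromo-2β,3α-dihydroxy-9(10→5)abeo-eudesma-1(10),11(13)-dien-12,8β-olide F10. Caesium angelate (11, Cs2CO3, DMF, 0 °C) displaces the bromide by SN2, which never activates the acid carbonyl and so cannot isomerise the Z-alkene, and gives 13.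

**Further compounds**
F1 | step 1 | (7R,8R,10R)-eudesma-4,11(13)-dien-12,8β-olide | C=C1C(=O)O[C@@H]2C[C@@]3(C)CCCC(C)=C3C[C@H]12
F2 | step 1 | 3-oxo-eudesma-4,11(13)-dien-12,8β-olide | C=C1C(=O)O[C@@H]2C[C@@]3(C)CCC(=O)C(C)=C3C[C@H]12
F3 | step 1 | (3S)-3β-hydroxy-eudesma-4,11(13)-dien-12,8β-olide | C=C1C(=O)O[C@@H]2C[C@@]3(C)CC[C@H](O)C(C)=C3C[C@H]12
F4 | step 1 | 3β-hydroxy-4β,5β-epoxy-eudesm-11(13)-en-12,8β-olide | C=C1C(=O)O[C@@H]2C[C@@]3(C)CC[C@H](O)[C@]4(C)O[C@]34C[C@H]12
F5 | step 1 | 3β,4β-dihydroxy-9(10→5)abeo-eudesma-1(10),11(13)-dien-12,8β-olide (4α-CH3) | C=C1C(=O)O[C@@H]2C[C@@]3(C[C@H]12)C(C)=CC[C@H](O)[C@]3(C)O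
F6 | step 1 | 3-oxo-9(10→5)abeo-eudesma-1(10),11(13)-dien-12,8β-olide (4β-CH3) | C=C1C(=O)O[C@@H]2C[C@@]3(C[C@H]12)C(C)=CCC(=O)[C@@H]3C
F7 | step 1 | 2β-hydroxy-3-oxo-9(10→5)abeo-eudesma-1(10),11(13)-dien-12,8β-olide | C=C1C(=O)O[C@@H]2C[C@@]3(C[C@H]12)C(C)=C[C@H](O)C(=O)[C@@H]3C
F8 | step 5 | 2β,3α-bis(triethylsilyloxy)-9(10→5)abeo-eudesma-1(10),11(13)-dien-12,8β-olide | C=C1C(=O)O[C@@H]2C[C@@]3(C[C@H]12)C(C)=C[C@H](O[Si](CC)(CC)CC)[C@@H](O[Si](CC)(CC)CC)[C@@H]3C
F9 | step 5 | 14-hydroxy-2β,3α-bis(triethylsilyloxy)-9(10→5)abeo-eudesma-1(10),11(13)-dien-12,8β-olide | C=C1C(=O)O[C@@H]2C[C@@]3(C[C@H]12)C(CO)=C[C@H](O[Si](CC)(CC)CC)[C@@H](O[Si](CC)(CC)CC)[C@@H]3C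
F10 | step 6 | 14-bromo-2β,3α-dihydroxy-9(10→5)abeo-eudesma-1(10),11(13)-dien-12,8β-olide | C=C1C(=O)O[C@@H]2C[C@@]3(C[C@H]12)C(CBr)=C[C@H](O)[C@@H](O)[C@@H]3C
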